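**Plan**
- Retrosynthetic cuts, in order: the five methoxymethyl (MOM) ethers; the C3 epimer; the C2–C3 bond of the dihydrofuran ring (carbene C–H insertion); both aryl–C(=O) bonds (one aryl Grignard reagent, used twice); the C5–vinyl bond (Heck); the benzylic ether C–O bond (Mitsunobu).
- Forward order: ring A (a bromophenol acetate) is O-benzylated, converted to a Weinreb amide and Heck-extended; one double Weinreb ketone synthesis installs both 2,4-dioxygenated aryl ketones; diazo transfer follows; the dihydrofuran ring, the only ring to be made, is closed last.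
- Enabling feature: in the open precursor the O1–CH2–aryl methylene (future C2) sits on the phenol oxygen of ring A, 1,5 to the diazo carbon (future C3) on the neighbouring ring carbon C3a. Its C–H bonds are doubly activated (α-oxygen, para-oxygenated aryl), so a carbene at C3 can insert and close ring O1–C2–C3–C3a–C7a.
- Stereochemistry: C2 (S) from catalyst-controlled choice between the two enantiotopic methylene hydrogens; C3 (S) from thermodynamic epimerisation to the trans isomer; the E-alkene from the Heck reaction.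

Key step: step 8

Assumption 1: the target SMILES is read as the (2S,3S) isomer, with the 2-aryl and 3-aroyl groups trans on the dihydrofuran ring.
Assumption 2: the facial sense of Rh2(R-PTTL)4 on the diazo ketone is taken by analogy with ortho-benzyloxy aryldiazoacetates, where the S-configured catalyst family is understood to give the 2R series; if the sense is reversed here, Rh2(S-PTTL)4 is used with no other change.

**Route**

Step 1
Reactants: 1 4-hydroxybenzyl alcohol
Product: 2 [4-(methoxymethoxy)phenyl]methanol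
Conditions: MOMCl (1.05 equiv), K2CO3, acetone, 0 °C → rt
Reagents that add atoms: chloromethyl methyl ether (MOMCl), COCCl
Why: Williamson-type O-alkylation in which K2CO3 deprotonates only the phenol, far more acidic than the benzylic alcohol, so the phenoxide alone should be alkylated.

Step 2
Reactants: 2 [4-(methoxymethoxy)phenyl]methanol; 3 methyl 2-(5-bromo-2-hydroxyphenyl)acetate
Product: 4 methyl 2-[5-bromo-2-[[4-(methoxymethoxy)phenyl]methoxy]phenyl]acetate
Conditions: PPh3, DIAD, THF, 0 °C → rt
Reagents that add atoms: none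
Why: Mitsunobu etherification of an acidic phenol with a primary benzylic alcohol under neutral conditions, which should leave the methyl ester, the aryl bromide and the acetal untouched.

Step 3
Reactants: 4 methyl 2-[5-bromo-2-[[4-(methoxymethoxy)phenyl]methoxy]phenyl]acetate
Product: 5 2-[5-bromo-2-[[4-(methoxymethoxy)phenyl]methoxy]phenyl]-N-methoxy-N-methylacetamide
Conditions: MeNH(OMe)·HCl (1.5 equiv), i-PrMgCl (3.0 equiv), THF, −20 °C
Reagents that add atoms: N,O-dimethylhydroxylamine hydrochloride, CNOC.Cl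
Why: Direct ester aminolysis by the chloromagnesium amide of N,O-dimethylhydroxylamine (Weinreb amide formation) at a temperature where bromine–magnesium exchange on the electron-rich aryl bromide should not compete.

Step 4
Reactants: 5 2-[5-bromo-2-[[4-(methoxymethoxy)phenyl]methoxy]phenyl]-N-methoxy-N-methylacetamide; 6 N-methoxy-N-methylprop-2-enamide
Product: 7 (E)-N-methoxy-3-[3-[2-[methoxy(methyl)amino]-2-oxoethyl]-4-[[4-(methoxymethoxy)phenyl]methoxy]phenyl]-N-methylprop-2-enamide
Conditions: Pd(OAc)2 (5 mol %), P(o-tol)3 (10 mol %), Et3N, DMF, 100 °C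
Reagents that add atoms: none
Why: Mizoroki–Heck coupling of the aryl bromide with the electron-poor acrylamide, in which syn-insertion and syn-β-hydride elimination should give the E-alkene while both Weinreb amides stay inert to zerovalent palladium and Et3N.

Step 5
Reactants: 8 4-bromobenzene-1,3-diol
Product: 9 1-bromo-2,4-bis(methoxymethoxy)benzene
Conditions: MOMCl (2.4 equiv), i-Pr2NEt, CH2Cl2, 0 °C → rt
Reagents that add atoms: chloromethyl methyl ether (MOMCl), COCCl
Why: Twofold O-alkylation of the resorcinol to the bis-acetal, whose ortho oxygen should later stabilise the arylmagnesium reagent by chelation.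

Step 6
Reactants: 7 (E)-N-methoxy-3-[3-[2-[methoxy(methyl)amino]-2-oxoethyl]-4-[[4-(methoxymethoxy)phenyl]methoxy]phenyl]-N-methylprop-2-enamide; 9 1-bromo-2,4-bis(methoxymethoxy)benzene (3 equiv)
Product: 11 (E)-1-[2,4-bis(methoxymethoxy)phenyl]-3-[3-[2-[2,4-bis(methoxymethoxy)phenyl]-2-oxoethyl]-4-[[4-(methoxymethoxy)phenyl]methoxy]phenyl]prop-2-en-1-one, via arylmagnesium bromide 10 (not isolated)
Conditions: 9, Mg turnings, LiCl, THF, rt; then 7, THF, 0 °C → rt; aq. NH4Cl
Reagents that add atoms: none
Why: Weinreb ketone synthesis run twice in one flask, in which the aryl Grignard should add 1,2 to each N-methoxy-N-methylamide and the magnesium-chelated tetrahedral adducts should persist until work-up, so that neither over-addition nor conjugate addition to the cinnamoyl unit is expected and the E-alkene is kept.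

Step 7
Reactants: 11 (E)-1-[2,4-bis(methoxymethoxy)phenyl]-3-[3-[2-[2,4-bis(methoxymethoxy)phenyl]-2-oxoethyl]-4-[[4-(methoxymethoxy)phenyl]methoxy]phenyl]prop-2-en-1-one
Product: 12 (E)-1-[2,4-bis(methoxymethoxy)phenyl]-3-[3-[2-[2,4-bis(methoxymethoxy)phenyl]-1-diazo-2-oxoethyl]-4-[[4-(methoxymethoxy)phenyl]methoxy]phenyl]prop-2-en-1-one
Conditions: p-ABSA (1.5 equiv), DBU (1.5 equiv), MeCN, 0 °C, dark
Reagents that add atoms: 4-acetamidobenzenesulfonyl azide (p-ABSA), CC(=O)Nc1ccc(cc1)S(=O)(=O)N=[N+]=[N-]
Why: Regitz diazo transfer in which DBU forms the benzylic enolate of the deoxybenzoin, the only CH acid present, and this enolate should capture the sulfonyl azide (a much stronger electrophile than the chalcone) before intermolecular Michael addition can compete.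

Step 8
Reactants: 12 (E)-1-[2,4-bis(methoxymethoxy)phenyl]-3-[3-[2-[2,4-bis(methoxymethoxy)phenyl]-1-diazo-2-oxoethyl]-4-[[4-(methoxymethoxy)phenyl]methoxy]phenyl]prop-2-en-1-one
Product: 13 (E)-1-[2,4-bis(methoxymethoxy)phenyl]-3-[(2S,3R)-3-[2,4-bis(methoxymethoxy)benzoyl]-2-[4-(methoxymethoxy)phenyl]-2,3-dihydro-1-benzofuran-5-yl]prop-2-en-1-one (cis)
Conditions: Rh2(R-PTTL)4 [dirhodium tetrakis(N-phthaloyl-(R)-tert-leucinate)] (1 mol %), toluene (0.01 M), 4 Å MS, −40 → 0 °C
Reagents that add atoms: none
Why: Rh2(R-PTTL)4 expels N2 from 12 to give a rhodium-bound aryl(aroyl) carbene whose carbene carbon (future C3), held on ring A next to the benzyloxy oxygen, inserts through a concerted, hydride-transfer-like three-centre transition state into one C–H bond of the O–CH2–aryl methylene (future C2). The closest known reaction type is the enantioselective intramolecular 1,5 C–H insertion of ortho-benzyloxy aryldiazoacetates to cis-2-aryl-2,3-dihydrobenzofuran-3-carboxylates, here with an aryl ketone as the acceptor in place of an ester. The one ring that closes is the dihydrofuran ring O1–C2–C3–C3a–C7a, made by C2–C3 bond formation in the 1,5-insertion mode (five-membered cyclic transition state counting the carbene carbon as atom 1 and the methylene carbon as atom 5). C2 is set by the catalyst, whose chiral phthalimido-carboxylate pocket should let the carbene reach only one of the two enantiotopic methylene hydrogens, and C3 arises in the same event, expected cis to the C2 aryl group, which is of no consequence because step 9 resets it. The step needs chemoselectivity for this C–H bond over oxonium-ylide formation or 1,6-insertion at the ortho methoxymethoxy group of the aroyl ring and over any reaction with the chalcone, and it should be secured by the five-membered transition state, the double activation of the methylene hydrogens (α-oxygen and para-alkoxyphenyl), the tempered reactivity of a donor/acceptor carbene, low temperature and high dilution.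

Step 9
Reactants: 13 (E)-1-[2,4-bis(methoxymethoxy)phenyl]-3-[(2S,3R)-3-[2,4-bis(methoxymethoxy)benzoyl]-2-[4-(methoxymethoxy)phenyl]-2,3-dihydro-1-benzofuran-5-yl]prop-2-en-1-one
Product: 14 (E)-1-[2,4-bis(methoxymethoxy)phenyl]-3-[(2S,3S)-3-[2,4-bis(methoxymethoxy)benzoyl]-2-[4-(methoxymethoxy)phenyl]-2,3-dihydro-1-benzofuran-5-yl]prop-2-en-1-one (trans)
Conditions: DBU (0.3 equiv), CH2Cl2, rt
Reagents that add atoms: none
Why: Thermodynamic epimerisation of the α-aryl ketone centre C3 through its enolate should place the aroyl group trans to the C2 aryl group, while C2 carries no acidic hydrogen and ring opening by β-elimination of the phenoxide would be the stereoelectronically disfavoured reverse of a 5-endo-trig closure, so the 2S centre from step 8 should be kept.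

Step 10
Reactants: 14 (E)-1-[2,4-bis(methoxymethoxy)phenyl]-3-[(2S,3S)-3-[2,4-bis(methoxymethoxy)benzoyl]-2-[4-(methoxymethoxy)phenyl]-2,3-dihydro-1-benzofuran-5-yl]prop-2-en-1-one
Product: 15 (E)-3-[(2S,3S)-3-(2,4-dihydroxybenzoyl)-2-(4-hydroxyphenyl)-2,3-dihydro-1-benzofuran-5-yl]-1-(2,4-dihydroxyphenyl)prop-2-en-1-one (CNP0288976.2)
Conditions: HCl (1.25 M in MeOH), THF co-solvent, rt → 40 °C
Reagents that add atoms: none
Why: Acid-catalysed acetal solvolysis (MOM ether cleavage) should free all five phenols under conditions commonly used on 2'-hydroxychalcones, and since the trans C3 centre is already the thermodynamic epimer and C2 has no acidic hydrogen, neither stereocentre should change.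

**Compound list**
1 | 4-hydroxybenzyl alcohol | OCc1ccc(O)cc1 | starting material
2 | [4-(methoxymethoxy)phenyl]methanol | COCOc1ccc(CO)cc1 | intermediate
3 | methyl 2-(5-bromo-2-hydroxyphenyl)acetate | COC(=O)Cc1cc(Br)ccc1O | starting material
4 | methyl 2-[5-bromo-2-[[4-(methoxymethoxy)phenyl]methoxy]phenyl]acetate | COC(=O)Cc1cc(Br)ccc1OCc1ccc(OCOC)cc1 | intermediate
5 | 2-[5-bromo-2-[[4-(methoxymethoxy)phenyl]methoxy]phenyl]-N-methoxy-N-methylacetamide | CON(C)C(=O)Cc1cc(Br)ccc1OCc1ccc(OCOC)cc1 | intermediate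
6 | N-methoxy-N-methylprop-2-enamide | C=CC(=O)N(C)OC | starting material
7 | (E)-N-methoxy-3-[3-[2-[methoxy(methyl)amino]-2-oxoethyl]-4-[[4-(methoxymethoxy)phenyl]methoxy]phenyl]-N-methylprop-2-enamide | CON(C)C(=O)/C=C/c1ccc(OCc2ccc(OCOC)cc2)c(CC(=O)N(C)OC)c1 | intermediate
8 | 4-bromobenzene-1,3-diol | Oc1ccc(Br)c(O)c1 | starting material
9 | 1-bromo-2,4-bis(methoxymethoxy)benzene | COCOc1ccc(Br)c(OCOC)c1 | intermediate
10 | [2,4-bis(methoxymethoxy)phenyl]magnesium bromide | COCOc1ccc([Mg]Br)c(OCOC)c1 | intermediate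
11 | (E)-1-[2,4-bis(methoxymethoxy)phenyl]-3-[3-[2-[2,4-bis(methoxymethoxy)phenyl]-2-oxoethyl]-4-[[4-(methoxymethoxy)phenyl]methoxy]phenyl]prop-2-en-1-one | COCOc1ccc(C(=O)/C=C/c2ccc(OCc3ccc(OCOC)cc3)c(CC(=O)c3ccc(OCOC)cc3OCOC)c2)c(OCOC)c1 | intermediate
12 | (E)-1-[2,4-bis(methoxymethoxy)phenyl]-3-[3-[2-[2,4-bis(methoxymethoxy)phenyl]-1-diazo-2-oxoethyl]-4-[[4-(methoxymethoxy)phenyl]methoxy]phenyl]prop-2-en-1-one | COCOc1ccc(C(=O)/C=C/c2ccc(OCc3ccc(OCOC)cc3)c(C(=[N+]=[N-])C(=O)c3ccc(OCOC)cc3OCOC)c2)c(OCOC)c1 | intermediate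
13 | (E)-1-[2,4-bis(methoxymethoxy)phenyl]-3-[(2S,3R)-3-[2,4-bis(methoxymethoxy)benzoyl]-2-[4-(methoxymethoxy)phenyl]-2,3-dihydro-1-benzofuran-5-yl]prop-2-en-1-one (cis) | O=C(/C=C/c1ccc2c(c1)[C@@H](C(=O)c1ccc(OCOC)cc1OCOC)[C@@H](c1ccc(OCOC)cc1)O2)c1ccc(OCOC)cc1OCOC | intermediate
14 | (E)-1-[2,4-bis(methoxymethoxy)phenyl]-3-[(2S,3S)-3-[2,4-bis(methoxymethoxy)benzoyl]-2-[4-(methoxymethoxy)phenyl]-2,3-dihydro-1-benzofuran-5-yl]prop-2-en-1-one (trans) | O=C(/C=C/c1ccc2c(c1)[C@H](C(=O)c1ccc(OCOC)cc1OCOC)[C@@H](c1ccc(OCOC)cc1)O2)c1ccc(OCOC)cc1OCOC | intermediate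
15 | (E)-3-[(2S,3S)-3-(2,4-dihydroxybenzoyl)-2-(4-hydroxyphenyl)-2,3-dihydro-1-benzofuran-5-yl]-1-(2,4-dihydroxyphenyl)prop-2-en-1-one | O=C(/C=C/c1ccc2c(c1)[C@H](C(=O)c1ccc(O)cc1O)[C@@H](c1ccc(O)cc1)O2)c1ccc(O)cc1O | target

**Count**
Total steps: 10. Longest linear sequence: 9 steps (steps 1, 2, 3, 4, 6, 7, 8, 9, 10); step 5 is a one-step side branch.

**Steps most likely to fail**

Step 8. The rhodium carbene may be diverted to the ortho methoxymethoxy group of the aroyl ring (oxonium ylide followed by 1,2-shift, or 1,6-insertion into the acetal CH2), or the ketone acceptor may lower facial discrimination. The fallback moves the ring closure to the ester level, where no such neighbouring oxygen exists and the substrate class has the closest precedent. It sets out from 4. Diazo transfer (p-ABSA, DBU, MeCN) should give methyl 2-[5-bromo-2-[[4-(methoxymethoxy)phenyl]methoxy]phenyl]-2-diazoacetate F1. Rh2(R-PTTL)4 in toluene at −60 °C should then give methyl (2S,3R)-5-bromo-2-[4-(methoxymethoxy)phenyl]-2,3-dihydro-1-benzofuran-3-carboxylate F2. NaOMe in MeOH followed by aqueous LiOH should epimerise and hydrolyse it to (2S,3S)-5-bromo-2-[4-(methoxymethoxy)phenyl]-2,3-dihydro-1-benzofuran-3-carboxylic acid F3. Coupling with MeNH(OMe)·HCl (EDC·HCl, HOBt, i-Pr2NEt) should give (2S,3S)-5-bromo-N-methoxy-2-[4-(methoxymethoxy)phenyl]-N-methyl-2,3-dihydro-1-benzofuran-3-carboxamide F4. Heck coupling with 6 under the conditions of step 4 should give (2S,3S)-N-methoxy-5-[(E)-3-[methoxy(methyl)amino]-3-oxoprop-1-enyl]-2-[4-(methoxymethoxy)phenyl]-N-methyl-2,3-dihydro-1-benzofuran-3-carboxamide F5. Addition of excess 10 as in step 6 comes back to the route at 14; any cis isomer 13 formed on protonation is converged by step 9.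

Step 7. The DBU-generated enolate may add to the chalcone of a second molecule (Michael oligomerisation) before it captures the sulfonyl azide, or the diazo group may slowly undergo dipolar cycloaddition with the enone. The fallback keeps the enone out of the molecule until the ring is closed. It sets out from 5. A single Weinreb ketone synthesis with 10 should give 1-[2,4-bis(methoxymethoxy)phenyl]-2-[5-bromo-2-[[4-(methoxymethoxy)phenyl]methoxy]phenyl]ethanone F6. Diazo transfer (p-ABSA, DBU) should give 1-[2,4-bis(methoxymethoxy)phenyl]-2-[5-bromo-2-[[4-(methoxymethoxy)phenyl]methoxy]phenyl]-2-diazoethanone F7. The insertion conditions of step 8 should give [(2S,3R)-5-bromo-2-[4-(methoxymethoxy)phenyl]-2,3-dihydro-1-benzofuran-3-yl]-[2,4-bis(methoxymethoxy)phenyl]methanone F8. Separately, 6 and 10 should give 1-[2,4-bis(methoxymethoxy)phenyl]prop-2-en-1-one F9, with inverse quench into cold dilute HCl so that the liberated amine does not add to the enone. Heck coupling of F8 with F9 (Pd(OAc)2, P(o-tol)3, Et3N, DMF, 90 °C) comes back to the route at 13; partial epimerisation to 14 under Et3N is harmless because step 9 follows.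

Step 6. The aryl Grignard reagent may deprotonate the arylacetyl Weinreb amide instead of adding to it, leaving a mono-ketone, or may add in a conjugate sense to the cinnamoyl amide. The fallback lowers the oxidation level of both electrophiles so that addition should be much faster than deprotonation. It sets out from 7. Reduction with i-Bu2AlH (2.4 equiv, THF, −78 °C) should give (E)-3-[4-[[4-(methoxymethoxy)phenyl]methoxy]-3-(2-oxoethyl)phenyl]prop-2-enal F10, used crude. Addition of 10 at −78 °C should give (E)-1-[2,4-bis(methoxymethoxy)phenyl]-3-[3-[2-[2,4-bis(methoxymethoxy)phenyl]-2-hydroxyethyl]-4-[[4-(methoxymethoxy)phenyl]methoxy]phenyl]prop-2-en-1-ol F11 as a diastereomer mixture. Oxidation of both carbinols with Dess–Martin periodinane (CH2Cl2, NaHCO3) comes back to the route at 11.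

**Further compounds**
F1 | step 8 | methyl 2-[5-bromo-2-[[4-(methoxymethoxy)phenyl]methoxy]phenyl]-2-diazoacetate | COC(=O)C(=[N+]=[N-])c1cc(Br)ccc1OCc1ccc(OCOC)cc1
F2 | step 8 | methyl (2S,3R)-5-bromo-2-[4-(methoxymethoxy)phenyl]-2,3-dihydro-1-benzofuran-3-carboxylate | Brc1ccc2c(c1)[C@@H](C(=O)OC)[C@@H](c1ccc(OCOC)cc1)O2
F3 | step 8 | (2S,3S)-5-bromo-2-[4-(methoxymethoxy)phenyl]-2,3-dihydro-1-benzofuran-3-carboxylic acid | Brc1ccc2c(c1)[C@H](C(=O)O)[C@@H](c1ccc(OCOC)cc1)O2
F4 | step 8 | (2S,3S)-5-bromo-N-methoxy-2-[4-(methoxymethoxy)phenyl]-N-methyl-2,3-dihydro-1-benzofuran-3-carboxamide | Brc1ccc2c(c1)[C@H](C(=O)N(C)OC)[C@@H](c1ccc(OCOC)cc1)O2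
F5 | step 8 | (2S,3S)-N-methoxy-5-[(E)-3-[methoxy(methyl)amino]-3-oxoprop-1-enyl]-2-[4-(methoxymethoxy)phenyl]-N-methyl-2,3-dihydro-1-benzofuran-3-carboxamide | CON(C)C(=O)/C=C/c1ccc2c(c1)[C@H](C(=O)N(C)OC)[C@@H](c1ccc(OCOC)cc1)O2
F6 | step 7 | 1-[2,4-bis(methoxymethoxy)phenyl]-2-[5-bromo-2-[[4-(methoxymethoxy)phenyl]methoxy]phenyl]ethanone | COCOc1ccc(C(=O)Cc2cc(Br)ccc2OCc2ccc(OCOC)cc2)c(OCOC)c1
F7 | step 7 | 1-[2,4-bis(methoxymethoxy)phenyl]-2-[5-bromo-2-[[4-(methoxymethoxy)phenyl]methoxy]phenyl]-2-diazoethanone | COCOc1ccc(C(=O)C(=[N+]=[N-])c2cc(Br)ccc2OCc2ccc(OCOC)cc2)c(OCOC)c1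
F8 | step 7 | [(2S,3R)-5-bromo-2-[4-(methoxymethoxy)phenyl]-2,3-dihydro-1-benzofuran-3-yl]-[2,4-bis(methoxymethoxy)phenyl]methanone | Brc1ccc2c(c1)[C@@H](C(=O)c1ccc(OCOC)cc1OCOC)[C@@H](c1ccc(OCOC)cc1)O2
F9 | step 7 | 1-[2,4-bis(methoxymethoxy)phenyl]prop-2-en-1-one | C=CC(=O)c1ccc(OCOC)cc1OCOC
F10 | step 6 | (E)-3-[4-[[4-(methoxymethoxy)phenyl]methoxy]-3-(2-oxoethyl)phenyl]prop-2-enal | O=C/C=C/c1ccc(OCc2ccc(OCOC)cc2)c(CC=O)c1
F11 | step 6 | (E)-1-[2,4-bis(methoxymethoxy)phenyl]-3-[3-[2-[2,4-bis(methoxymethoxy)phenyl]-2-hydroxyethyl]-4-[[4-(methoxymethoxy)phenyl]methoxy]phenyl]prop-2-en-1-ol (diastereomer mixture) | COCOc1ccc(C(O)/C=C/c2ccc(OCc3ccc(OCOC)cc3)c(CC(O)c3ccc(OCOC)cc3OCOC)c2)c(OCOC)c1
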